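1.6 s is the half-life of D, shorter than the 0.18 min forward half-life of G going to L, so I took elm to hold 17.6 mM of X from the start, taking each G at 0.243 /s, faster than G leaves for L at 0.0642 /s.

| setting | ash | elm | maple | oak |
|---|---|---|---|---|
| G | 16 mM (fed, over 3.20 min) | 16 mM | 16 mM | 16 mM |
| D | 1.10 equiv | 1.10 equiv | 1.10 equiv (fed, over 3.20 min) | 1.10 equiv |
| time | 4.0 min | 4.0 min | 4.0 min |  |
| remark | a stirred flask in which G is dosed at a steady rate over 3.20 min without added volume, worked up at 4.0 min | everything together in a closed stirred flask, run for 4.0 min | a stirred flask in which D is dosed at a steady rate over 3.20 min without added volume, worked up at 4.0 min | a single well-mixed tank run continuously and read at steady state, 4.0 min in it on average |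

- the set-up with the highest amount of L.X at the outlet or at the end, in percent of the G put in ("none" if the first two lie within 2 percentage points) (ash / elm / maple / oak / none)
- amount of L.X at the outlet or at the end, in percent of the G put in, ash
- amount of L.X at the outlet or at the end, in percent of the G put in, elm
- amount of L.X at the outlet or at the end, in percent of the G put in, maple
- amount of L.X at the outlet or at the end, in percent of the G put in, oak

    G + X → G.X (k1 = 13.8 /M/s)
    2 L → L2 (k2 = 0.110 /M/s)
    L.X ⇌ E (K3 = 0.82, k3 = 0.0279 /s)
    L + X → L.X (k4 = 1.15 /M/s)
    G ⇌ L (K5 = 7.0, k5 = 0.0642 /s)
    D → X (k6 = 0.426 /s)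

- percent here means G units held: one L2 counts as two
- for a step with 2 of a species take k times the square, and two of it per event
- the stated concentrations are those of everything mixed, before any reaction; amounts are the same in each set-up
- the feed brings no volume worth counting
- run time (ash): 4.0 min

I reckoned elm by hand. Each G has two exits, so I took the rate to L over the sum of the rates to L and to G.X. That gave three values:

- [X] at full charge: 20.9%
- [X] at its floor of 1.60 mM, the excess of X over G: 74.4%
- [X] replaced by its mean over the burst, each caught G taking one X: 28.2%

This last figure is the escape share, the selectivity between L and G.X: the part of G that reaches L before X catches it. It left 6.11 mM of X. To check the error, I averaged the shares at the two ends of the burst instead, which gave 32.1%, higher by 3.9 percentage points.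

The pair L.X and E relaxes in 0.187 min, short against 4.0 min, and holds 54.9% as L.X. That gave a bracket for L.X in elm:

- Above, each escaped L ends in the pair: 15.5%
- Below, each L returning to G is lost, dimer loss is taken at the top [L], and [X] is 3.85 mM, so capture is 30.4% and L.X is 4.70%

The forecast put maple first, on the ground that “slow X lets G become L first”, with ash 7.1%, elm 8.9%, maple 18.4% and oak 10%. Its elm figure lies inside my bracket. It put the G burned in elm at about 10 mM, where my share gave 11.5 mM.

The simulation gave maple first, with ash 7.78%, elm 9.74%, maple 18.1% and oak 10.2%. Elm lies inside the bracket. Maple's lead over oak, 7.9 points, is wider than the margin of 2 points, and for the forecast's choice to fail, a run would have to close that gap.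

The neighbour is elm with 0.660 equiv of D instead of 1.10 equiv. The same reckoning, from 10.6 mM of X, raised the escape share from 28.2% to 43.5%, which leaves 56.5% of the G charged for G.X. The neighbour's G.X stood at 56.2%. My upper estimate for its L.X was 23.9%, and L.X ended at 4.99%, with L at 23.7%.

The numbers are made up; the result is computed.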